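**Plan**

1. The target has no stereocentre. Going round ring A, carbon and oxygen substituents alternate (C-methyl, OH, bridging CH2, OH, isobutyryl, OH). The ring is cut at two bonds: the one joining the bridge-bearing carbon to the hydroxyl carbon that lies between bridge and isobutyryl group, and the one joining the isobutyryl-bearing carbon to the hydroxyl carbon that lies between isobutyryl and C-methyl group. This leaves a four-carbon 1,3-dioxygenated piece (C–OH, C–CH3, C–OH, C–CH2; an α-methyl β-keto ester used as its bis-silyl dienol ether) and a two-carbon 3-alkoxy ynone (the remaining C–OH carbon and the acyl-bearing carbon) that already carries the isobutyryl group.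
2. Behind the diene the cuts are: the ester-side C–C bond of the β-keto ester (decarboxylative Claisen), the two chain carbons beyond the bridge carbon (reductive Knoevenagel), the bridge carbon itself (formylation at C8), the pyranone ring (acylation/oxa-Michael) and the phenol C–O bond (C–H borylation/oxidation of 2,6-dimethoxytoluene).
3. Forward order: ring B arene, then the pyranone ring, the C8 side chain, the β-keto ester and the tris(silyl) diene. Ring A is built last by benzannulation with the ynone, and one global O-dealkylation finishes the synthesis.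
4. Stereochemistry: nothing to set in the target. The only controlled element is the Z enol-ether double bond of the diene (kinetic deprotonation), which keeps the CH2 group outside the s-cis diene.

Key step: step 11

Remark on the chemistry: potassium methyl methylmalonate is taken as a purchasable reagent (otherwise one half-saponification of dimethyl methylmalonate with KOH). The chromanone keeps its usual numbering; the carbons of ring A are named by the substituent they carry.

**Route**

Step 1
Reactants: 1 2,6-dimethoxytoluene
Product: 2 2-(3,5-dimethoxy-4-methylphenyl)-4,4,5,5-tetramethyl-1,3,2-dioxaborolane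
Conditions: B2pin2 (1.0 equiv), [Ir(OMe)(cod)]2 (1.5 mol %), 4,4'-di-tert-butyl-2,2'-bipyridine (3 mol %), THF, 80 °C
Reagents that add atoms: bis(pinacolato)diboron, CC1(C)OB(OC1(C)C)B1OC(C)(C)C(C)(C)O1
Why: Iridium-catalysed aromatic C–H borylation is sterically controlled, and the C–H para to the methyl group is the only one without an ortho neighbour, so a single boronate should form.

Step 2
Reactants: 2 2-(3,5-dimethoxy-4-methylphenyl)-4,4,5,5-tetramethyl-1,3,2-dioxaborolane
Product: 3 3,5-dimethoxy-4-methylphenol
Conditions: H2O2 (30 % aq), NaOH, THF, 0 °C → rt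
Reagents that add atoms: hydrogen peroxide, OO
Why: Alkaline peroxide oxidation of an arylboronate (1,2-aryl shift from boron to oxygen) should give the phenol at the borylated position.

Step 3
Reactants: 3 3,5-dimethoxy-4-methylphenol; 4 3-methylbut-2-enoic acid
Product: 5 5,7-dimethoxy-2,2,6-trimethylchroman-4-one
Conditions: P2O5/MeSO3H (1:10 w/w), 70 °C
Reagents that add atoms: none
Why: Friedel–Crafts acylation at one of the two equivalent positions ortho to the phenol followed by intramolecular oxa-Michael addition is the standard 2,2-dimethylchroman-4-one synthesis, and with a single free OH only one pyranone regioisomer can form.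

Step 4
Reactants: 5 5,7-dimethoxy-2,2,6-trimethylchroman-4-one
Product: 6 5,7-dimethoxy-2,2,6-trimethyl-4-oxochroman-8-carbaldehyde
Conditions: Cl2CHOMe, TiCl4, CH2Cl2, −20 → 0 °C; then cold aq HCl
Reagents that add atoms: dichloromethyl methyl ether, COC(Cl)Cl; water, O
Why: Rieche formylation should occur at C8, the only unsubstituted ring carbon, which is activated by two ortho oxygens and one para oxygen.

Step 5
Reactants: 6 5,7-dimethoxy-2,2,6-trimethyl-4-oxochroman-8-carbaldehyde; 7 Meldrum's acid (2,2-dimethyl-1,3-dioxane-4,6-dione)
Product: 10 3-(5,7-dimethoxy-2,2,6-trimethyl-4-oxochroman-8-yl)propanoic acid, via arylidene Meldrum's acid 8 (not isolated), via benzyl Meldrum's acid 9 (not isolated)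
Conditions: HCO2H/Et3N (5:2), 95–100 °C; then aq HCl
Reagents that add atoms: none
Why: This is a one-pot reductive Knoevenagel sequence (condensation, conjugate hydride transfer from formate to the alkylidene Meldrum's acid, hydrolytic decarboxylation by the water released in the condensation), and the aryl ketone is inert to formate.

Step 6
Reactants: 10 3-(5,7-dimethoxy-2,2,6-trimethyl-4-oxochroman-8-yl)propanoic acid; 11 potassium methyl methylmalonate (potassium 3-methoxy-2-methyl-3-oxopropanoate)
Product: 13 methyl 5-(5,7-dimethoxy-2,2,6-trimethyl-4-oxochroman-8-yl)-2-methyl-3-oxopentanoate (racemic), via acyl imidazolide 12 (not isolated)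
Conditions: CDI, THF, rt; then 11, MgCl2, Et3N, MeCN, rt → 45 °C; 1 M HCl
Reagents that add atoms: 1,1'-carbonyldiimidazole, O=C(n1ccnc1)n1ccnc1 (its imidazole ring is present in 12 only and is lost again on the way to 13)
Why: The Masamune–Brooks decarboxylative Claisen condensation of an acyl imidazolide with a magnesium malonate half-ester runs under near-neutral conditions that should leave the enolisable chromanone untouched.

Step 7
Reactants: 13 methyl 5-(5,7-dimethoxy-2,2,6-trimethyl-4-oxochroman-8-yl)-2-methyl-3-oxopentanoate
Product: 14 methyl 5-(5,7-dimethoxy-2,2,6-trimethyl-4-oxochroman-8-yl)-2-methyl-3-(trimethylsilyloxy)pent-2-enoate (drawn Z; the geometry is erased in step 8)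
Conditions: TMSCl, Et3N, toluene, rt; filtration and concentration under argon
Reagents that add atoms: chlorotrimethylsilane, C[Si](C)(C)Cl
Why: O-silylation of the β-keto ester enol with TMSCl/Et3N is the standard first stage of 1,3-bis(silyloxy)diene synthesis, and the far less acidic aryl ketone should not be silylated by this reagent pair.

Step 8
Reactants: 14 methyl 5-(5,7-dimethoxy-2,2,6-trimethyl-4-oxochroman-8-yl)-2-methyl-3-(trimethylsilyloxy)pent-2-enoate
Product: 15 5,7-dimethoxy-8-[(2Z)-5-methoxy-4-methyl-3,5-bis(trimethylsilyloxy)penta-2,4-dien-1-yl]-2,2,6-trimethyl-4-(trimethylsilyloxy)-2H-chromene (ketene acetal geometry uncontrolled and without consequence)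
Conditions: LiN(i-Pr)2 (LDA, 2.3 equiv), THF, −78 °C; TMSCl (2.6 equiv), −78 → 0 °C; hexane, filtration under argon
Reagents that add atoms: chlorotrimethylsilane, C[Si](C)(C)Cl
Why: Kinetic γ-deprotonation of the silyl enol ether ester and O-silylation of the dienolate is the established second stage of Chan-type diene synthesis (Z enol ether expected when the terminal diene carbon carries a substituent); the chromanone is deprotonated as well, so a second equivalent of base converts it deliberately into its silyl enol ether, which masks the ketone during the key step.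

Step 9
Reactants: 16 2-methylpropanoyl chloride
Product: 17 N-methoxy-N,2-dimethylpropanamide
Conditions: MeNH(OMe)·HCl, pyridine, CH2Cl2, 0 °C → rt
Reagents that add atoms: N,O-dimethylhydroxylamine hydrochloride, CNOC.Cl
Why: N-Acylation of the hydroxylamine by the acid chloride should give the Weinreb amide.

Step 10
Reactants: 17 N-methoxy-N,2-dimethylpropanamide; 18 ethoxyacetylene
Product: 19 1-ethoxy-4-methylpent-1-yn-3-one
Conditions: 18, n-BuLi, THF, −78 °C; then 17, −78 → −20 °C; cold sat. aq NH4Cl
Reagents that add atoms: none
Why: Addition of lithium ethoxyacetylide to a Weinreb amide stops at the chelated tetrahedral intermediate, so the acid-sensitive alkoxy ynone is released only on the mild quench and over-addition is avoided.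

Step 11
Reactants: 15 5,7-dimethoxy-8-[(2Z)-5-methoxy-4-methyl-3,5-bis(trimethylsilyloxy)penta-2,4-dien-1-yl]-2,2,6-trimethyl-4-(trimethylsilyloxy)-2H-chromene; 19 1-ethoxy-4-methylpent-1-yn-3-one
Product: 22 8-[2-ethoxy-4,6-dihydroxy-5-methyl-3-(2-methylpropanoyl)benzyl]-5,7-dimethoxy-2,2,6-trimethylchroman-4-one, via cyclohexadiene cycloadduct 20 (not isolated), via tris(silyl) arene 21 (not isolated)
Conditions: toluene, 25 → 90 °C (sealed tube); then 1 M HCl, THF, rt
Reagents that add atoms: none
Why: Proposed new method: a 1-alkoxy-1,3-bis(silyloxy)diene has not been combined with a 3-alkoxy ynone in this way; the diene should bond through its CH terminus (the carbon next to the bridge CH2, largest HOMO coefficient) to the ethoxy-bearing β-carbon of the push–pull ynone and through its ketene-acetal carbon to the acyl-bearing α-carbon, either as an asynchronous [4+2] cycloaddition or as a Mukaiyama–Michael addition followed by 6-exo-trig Claisen-type attack of the allenyl silyl ether on the ester carbon, giving 20, which aromatises to 21 by 1,4-loss of methanol before acid removes the three trimethylsilyl groups and returns the chromanone. The closest known reactions are Diels–Alder benzannulations of Chan- and Brassard-type dienes with acetylenic esters, acetylenic ketones and haloquinones, and the formal [3+3] cyclisations of 1,3-bis(silyloxy)dienes with 3-alkoxyenones. Ring A closes intermolecularly, its two new bonds (bridge-bearing carbon to ethoxy-bearing carbon, acyl-bearing carbon to the former ketene-acetal carbon) being formed in the one operation ([4+2] mode), and no stereocentre is created because 20 aromatises. The step needs a single orientation and participation of the two diene termini rather than of the CH terminus together with the central methyl-bearing carbon: polarity matching of the nucleophilic CH terminus with the β-carbon secures the first, and the methyl group on the central carbon (the future C-methyl carbon of ring A) blocks the [3+3] aldol pathway because that carbon could not aromatise. The chromene silyl enol ether is a much weaker nucleophile than the ketene-acetal diene and should be left alone by the unactivated ynone, and the Z geometry of the enol ether keeps the arylmethyl group outside the s-cis diene.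

Step 12
Reactants: 22 8-[2-ethoxy-4,6-dihydroxy-5-methyl-3-(2-methylpropanoyl)benzyl]-5,7-dimethoxy-2,2,6-trimethylchroman-4-one
Product: 23 8-[2,4,6-trihydroxy-3-methyl-5-(2-methylpropanoyl)benzyl]-5,7-dihydroxy-2,2,6-trimethylchroman-4-one (target)
Conditions: BBr3 (8 equiv), CH2Cl2, −78 → 0 °C; then MeOH, H2O
Reagents that add atoms: none
Why: Lewis-acid dealkylation of aryl alkyl ethers: the ethyl ether and the C5 methyl ether each sit ortho to a carbonyl and should cleave with chelation assistance, and excess reagent should remove the hindered C7 methyl ether.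

**Compound list**

1 | 2,6-dimethoxytoluene | Cc1c(OC)cccc1OC | starting material
2 | 2-(3,5-dimethoxy-4-methylphenyl)-4,4,5,5-tetramethyl-1,3,2-dioxaborolane | Cc1c(OC)cc(cc1OC)B1OC(C)(C)C(C)(C)O1 | intermediate
3 | 3,5-dimethoxy-4-methylphenol | Cc1c(OC)cc(O)cc1OC | intermediate
4 | 3-methylbut-2-enoic acid | CC(C)=CC(=O)O | starting material
5 | 5,7-dimethoxy-2,2,6-trimethylchroman-4-one | COc1cc2OC(C)(C)CC(=O)c2c(OC)c1C | intermediate
6 | 5,7-dimethoxy-2,2,6-trimethyl-4-oxochroman-8-carbaldehyde | O=Cc1c(OC)c(C)c(OC)c2c1OC(C)(C)CC2=O | intermediate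
7 | Meldrum's acid (2,2-dimethyl-1,3-dioxane-4,6-dione) | CC1(C)OC(=O)CC(=O)O1 | starting material
8 | 5-[(5,7-dimethoxy-2,2,6-trimethyl-4-oxochroman-8-yl)methylidene]-2,2-dimethyl-1,3-dioxane-4,6-dione | CC1(C)OC(=O)C(=Cc2c(OC)c(C)c(OC)c3c2OC(C)(C)CC3=O)C(=O)O1 | intermediate
9 | 5-[(5,7-dimethoxy-2,2,6-trimethyl-4-oxochroman-8-yl)methyl]-2,2-dimethyl-1,3-dioxane-4,6-dione | CC1(C)OC(=O)C(Cc2c(OC)c(C)c(OC)c3c2OC(C)(C)CC3=O)C(=O)O1 | intermediate
10 | 3-(5,7-dimethoxy-2,2,6-trimethyl-4-oxochroman-8-yl)propanoic acid | OC(=O)CCc1c(OC)c(C)c(OC)c2c1OC(C)(C)CC2=O | intermediate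
11 | potassium methyl methylmalonate (potassium 3-methoxy-2-methyl-3-oxopropanoate) | COC(=O)C(C)C(=O)[O-].[K+] | starting material
12 | 8-[3-(imidazol-1-yl)-3-oxopropyl]-5,7-dimethoxy-2,2,6-trimethylchroman-4-one | O=C(CCc1c(OC)c(C)c(OC)c2c1OC(C)(C)CC2=O)n1ccnc1 | intermediate
13 | methyl 5-(5,7-dimethoxy-2,2,6-trimethyl-4-oxochroman-8-yl)-2-methyl-3-oxopentanoate (racemic) | COC(=O)C(C)C(=O)CCc1c(OC)c(C)c(OC)c2c1OC(C)(C)CC2=O | intermediate
14 | methyl (Z)-5-(5,7-dimethoxy-2,2,6-trimethyl-4-oxochroman-8-yl)-2-methyl-3-(trimethylsilyloxy)pent-2-enoate | COC(=O)/C(C)=C(\O[Si](C)(C)C)CCc1c(OC)c(C)c(OC)c2c1OC(C)(C)CC2=O | intermediate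
15 | 5,7-dimethoxy-8-[(2Z)-5-methoxy-4-methyl-3,5-bis(trimethylsilyloxy)penta-2,4-dien-1-yl]-2,2,6-trimethyl-4-(trimethylsilyloxy)-2H-chromene (drawn 4Z) | CO/C(O[Si](C)(C)C)=C(C)/C(O[Si](C)(C)C)=C/Cc1c(OC)c(C)c(OC)c2c1OC(C)(C)C=C2O[Si](C)(C)C | intermediate
16 | 2-methylpropanoyl chloride | CC(C)C(Cl)=O | starting material
17 | N-methoxy-N,2-dimethylpropanamide | CC(C)C(=O)N(C)OC | intermediate
18 | ethoxyacetylene | CCOC#C | starting material
19 | 1-ethoxy-4-methylpent-1-yn-3-one | CCOC#CC(=O)C(C)C | intermediate
20 | 1-[3-{[5,7-dimethoxy-2,2,6-trimethyl-4-(trimethylsilyloxy)-2H-chromen-8-yl]methyl}-2-ethoxy-6-methoxy-5-methyl-4,6-bis(trimethylsilyloxy)cyclohexa-1,4-dien-1-yl]-2-methylpropan-1-one (mixture of diastereomers) | COC1(O[Si](C)(C)C)C(C)=C(O[Si](C)(C)C)C(Cc2c(OC)c(C)c(OC)c3c2OC(C)(C)C=C3O[Si](C)(C)C)C(OCC)=C1C(=O)C(C)C | intermediate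
21 | 1-[3-{[5,7-dimethoxy-2,2,6-trimethyl-4-(trimethylsilyloxy)-2H-chromen-8-yl]methyl}-2-ethoxy-5-methyl-4,6-bis(trimethylsilyloxy)phenyl]-2-methylpropan-1-one | CCOc1c(Cc2c(OC)c(C)c(OC)c3c2OC(C)(C)C=C3O[Si](C)(C)C)c(O[Si](C)(C)C)c(C)c(O[Si](C)(C)C)c1C(=O)C(C)C | intermediate
22 | 8-[2-ethoxy-4,6-dihydroxy-5-methyl-3-(2-methylpropanoyl)benzyl]-5,7-dimethoxy-2,2,6-trimethylchroman-4-one | CCOc1c(Cc2c(OC)c(C)c(OC)c3c2OC(C)(C)CC3=O)c(O)c(C)c(O)c1C(=O)C(C)C | intermediate
23 | 8-[2,4,6-trihydroxy-3-methyl-5-(2-methylpropanoyl)benzyl]-5,7-dihydroxy-2,2,6-trimethylchroman-4-one | Cc1c(O)c(Cc2c(O)c(C)c(O)c3c2OC(C)(C)CC3=O)c(O)c(C(=O)C(C)C)c1O | target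

**Step count**

Total: 12 steps. Longest linear sequence: 10 steps (steps 1–8, 11, 12); the ynone branch (steps 9–10) is two steps.

**Steps most likely to fail**

Step 11 (proposed new method). The push–pull alkyne may be too weak a dienophile, so that the diene is lost to protodesilylation or oligomerisation before the first bond forms. The Michael adduct may also fail to close, or part of the material may add in the reverse orientation. The fallback uses known chemistry and gives up the benzannulation. It sets out from aldehyde 6. Chemoselective reduction of the aldehyde (NaBH4, 0.3 equiv, MeOH/THF, −20 °C) should give 8-(hydroxymethyl)-5,7-dimethoxy-2,2,6-trimethylchroman-4-one F1. In parallel, commercial 2-methylphloroglucinol is C-acylated with acid chloride 16 (AlCl3, PhNO2, 60 °C) to 1-(2,4,6-trihydroxy-3-methylphenyl)-2-methylpropan-1-one F2. Acid-catalysed Friedel–Crafts benzylation of F2 at its single free ring carbon with the benzylic cation from F1 (cat. p-TsOH, 1,4-dioxane, rt → 50 °C) should give 8-[2,4,6-trihydroxy-3-methyl-5-(2-methylpropanoyl)benzyl]-5,7-dimethoxy-2,2,6-trimethylchroman-4-one F3. F1 cannot self-condense because its ring is fully substituted. BBr3 under the conditions of step 12 then cleaves the two methyl ethers, and the route is rejoined at target 23.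

Step 8. The chromanone lithium enolate may expel the aryloxide (opening of the pyranone ring), γ-deprotonation of the dienol ether may be incomplete, or C-silylation may compete, all giving mixtures of a moisture-sensitive product that cannot be purified. The fallback avoids lithium enolates altogether and sets out from β-keto ester 13, bypassing 14. Soft enolisation with TMSOTf (3.5 equiv) and Et3N (4 equiv) in Et2O at 0 °C → rt silylates the chromanone and converts the β-keto ester into its bis-silyl dienol ether in one operation. Each carbonyl is activated by O-silylation and then deprotonated by the amine. The route is rejoined at 15 and no compound beyond the list is made (F0).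

Step 12. Acid-induced cleavage of the methylene bridge, opening of the pyranone with reclosure on the other ortho oxygen, or incomplete cleavage of the hindered C7 methyl ether may occur under the forcing Lewis-acid conditions. The fallback sets out from 22 and splits the dealkylation into a chelation-controlled stage and a nucleophilic stage. BCl3 (CH2Cl2, −78 → 0 °C) should cleave only the two ethers ortho to a carbonyl, giving 8-[2,4,6-trihydroxy-3-methyl-5-(2-methylpropanoyl)benzyl]-5-hydroxy-7-methoxy-2,2,6-trimethylchroman-4-one F4. The remaining C7 methyl ether, para to the chromanone carbonyl, is then removed by SN2 demethylation with NaSEt in DMF at 110 °C under argon, followed by acidic work-up. The route is rejoined at 23.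

**Further compounds**

F1 | step 11 | 8-(hydroxymethyl)-5,7-dimethoxy-2,2,6-trimethylchroman-4-one | OCc1c(OC)c(C)c(OC)c2c1OC(C)(C)CC2=O
F2 | step 11 | 1-(2,4,6-trihydroxy-3-methylphenyl)-2-methylpropan-1-one | CC(C)C(=O)c1c(O)cc(O)c(C)c1O
F3 | step 11 | 8-[2,4,6-trihydroxy-3-methyl-5-(2-methylpropanoyl)benzyl]-5,7-dimethoxy-2,2,6-trimethylchroman-4-one | CC(C)C(=O)c1c(O)c(C)c(O)c(Cc2c(OC)c(C)c(OC)c3c2OC(C)(C)CC3=O)c1O
F0 | step 8 | none | none
F4 | step 12 | 8-[2,4,6-trihydroxy-3-methyl-5-(2-methylpropanoyl)benzyl]-5-hydroxy-7-methoxy-2,2,6-trimethylchroman-4-one | CC(C)C(=O)c1c(O)c(C)c(O)c(Cc2c(OC)c(C)c(O)c3c2OC(C)(C)CC3=O)c1O
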